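The tetrahydrofuran O–C5–C6–C7–C11 (guaiane numbering) is made by contracting a six-membered ring. An intramolecular oxidopyrylium [5+2] cycloaddition builds the hydroazulene with the oxygen bridging C5 and C9; after transposition of the enone, this bridge lies in a 3,6-dihydro-2H-pyran O–C5–C6–C7=C8–C9. Methyl 2-diazopropanoate converts the allylic ether into an oxonium ylide whose [2,3]-shift moves carbon C11 from oxygen to C7. One operation adds C11–C13, sets C7 and quaternary C11, contracts the ring by one atom and leaves C8=C9 for lactonisation. The step exploits the fact that C7 is gamma to the C9–O bond of an oxygen that C5 already holds.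

Key step: step 10

Remark: guaiane numbering is used throughout (ring A = C1–C5; ring B = C1, C5–C10; ring C = O, C5, C6, C7, C11; ring D = lactone C7, C8, O, C12, C11; C13 on C11, C14 on C10, C15 on C4); α is below and β above the plane of the usual drawing. The target is read as the angelate (Z ester) with 1α-H, 2α-O, 4α-OH, 5β-O, 7α-H, 8α-H, 10α-CH3 and 11S.

Step 1
Reactants: 1 2-acetylfuran; 2 (E)-crotonaldehyde
Product: 4 (S,E)-1-(furan-2-yl)-3-hydroxyhex-4-en-1-one, via boron enolate 3 (not isolated)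
Conditions: (+)-Ipc2BCl, Et3N, Et2O, 0 °C; then 2, −78 → −20 °C; then H2O2, pH 7 buffer, MeOH
Reagents that add atoms: none
Why: Boron-mediated asymmetric aldol addition of a methyl ketone, in which the isopinocampheyl ligands of enolate 3 select the aldehyde face in a closed transition state (1,2-addition only) and should set the carbinol (future C2) as S; the antipodal reagent would give the R-carbinol.

Step 2
Reactants: 4 (S,E)-1-(furan-2-yl)-3-hydroxyhex-4-en-1-one
Product: 5 (2R,4S,E)-2-(furan-2-yl)hept-5-ene-2,4-diol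
Conditions: MeMgBr (3.5 equiv), CH2Cl2/Et2O, −78 °C
Reagents that add atoms: methylmagnesium bromide, C[Mg]Br
Why: Chelation-controlled Grignard addition, in which the magnesium alkoxide of the existing hydroxyl ties the ketone into a half-chair with the propenyl group pseudo-equatorial and methyl adds axially, which should place the new hydroxyl (future C4, R) syn to the first one when the furyl group is the chain end, so that the two oxygens end up cis on ring A.

Step 3
Reactants: 5 (2R,4S,E)-2-(furan-2-yl)hept-5-ene-2,4-diol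
Product: 6 (2R,4S,E)-2-(furan-2-yl)-2,4-bis(triethylsilyloxy)hept-5-ene
Conditions: Et3SiOTf (3 equiv), 2,6-lutidine, CH2Cl2, −78 → 0 °C
Reagents that add atoms: triethylsilyl trifluoromethanesulfonate, CC[Si](CC)(CC)OS(=O)(=O)C(F)(F)F
Why: Silyl triflate with a hindered base silylates the secondary and the tertiary alcohol without ionising the furyl carbinol, and no stereocentre is touched.

Step 4
Reactants: 6 (2R,4S,E)-2-(furan-2-yl)-2,4-bis(triethylsilyloxy)hept-5-ene
Product: 8 {5-[(2R,4S,E)-2,4-bis(triethylsilyloxy)hept-5-en-2-yl]furan-2-yl}methanol, via 5-lithiofuran 7 (not isolated)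
Conditions: n-BuLi, THF, −78 → 0 °C; then (CH2O)n, 0 °C → rt
Reagents that add atoms: formaldehyde (from paraformaldehyde), C=O
Why: Directed alpha-lithiation of a 2-alkylfuran at its free C5 position followed by hydroxymethylation, with the silyl ethers and the internal alkene inert to n-BuLi at this temperature; the new carbon becomes C9.

Step 5
Reactants: 8 {5-[(2R,4S,E)-2,4-bis(triethylsilyloxy)hept-5-en-2-yl]furan-2-yl}methanol
Product: 9 6-[(2R,4S,E)-2,4-bis(triethylsilyloxy)hept-5-en-2-yl]-6-hydroxy-2H-pyran-3(6H)-one (both C6 epimers)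
Conditions: NBS, NaHCO3, NaOAc, THF/H2O (4:1), 0 °C
Reagents that add atoms: water, O
Why: Achmatowicz rearrangement, in which the furan is oxidised much faster than the isolated alkene and only the primary hydroxyl can reclose onto the distal ketone because the tertiary one is silylated; the hemiketal centre is lost in step 6.

Step 6
Reactants: 9 6-[(2R,4S,E)-2,4-bis(triethylsilyloxy)hept-5-en-2-yl]-6-hydroxy-2H-pyran-3(6H)-one
Product: 12 2α,4α-bis(triethylsilyloxy)-5β,9β-epoxy-11,12,13-trinor-1αH,10βH-guai-6-en-8-one, via ketal mesylate 10 (not isolated), via oxidopyrylium betaine 11 (not isolated)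
Conditions: MsCl, i-Pr2NEt, MeCN, 0 °C; then 70 °C
Reagents that add atoms: none
Why: Intramolecular oxidopyrylium–alkene [5+2] cycloaddition, in which the three-atom tether can only span C5 and C1 on the side of the oxygen bridge (H1 anti to the bridge, hence the trans relation of H1 and O5), the (E)-alkene places C14 endo (10α), and the pyrylium face should be chosen by the tether, with the C2 silyloxy group trans to the forming C1–C10 bond and the C4 silyloxy group anti to the pyrylium oxygen.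

Step 7
Reactants: 12 2α,4α-bis(triethylsilyloxy)-5β,9β-epoxy-11,12,13-trinor-1αH,10βH-guai-6-en-8-one
Product: 13 8-(p-toluenesulfonylhydrazone) of 12
Conditions: TsNHNH2, THF, 4 Å MS, 50 °C
Reagents that add atoms: p-toluenesulfonyl hydrazide, Cc1ccc(cc1)S(=O)(=O)NN
Why: Condensation of the C8 ketone with the hydrazide under neutral conditions that spare the silyl ethers; no stereocentre changes.

Step 8
Reactants: 13 8-(p-toluenesulfonylhydrazone) of 12
Product: 15 2α,4α-bis(triethylsilyloxy)-5β,9β-epoxy-11,12,13-trinor-1αH,10βH-guai-7-ene, via allylic diazene 14 (not isolated)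
Conditions: catecholborane, CHCl3, 0 °C; then NaOAc·3H2O, 60 °C
Reagents that add atoms: none
Why: Reductive 1,3-transposition of an enone tosylhydrazone, in which hydride adds to C=N, acetate expels sulfinate, and the allylic diazene 14 loses N2 by a retro-ene shift that puts H on C6 and the alkene at C7=C8, next to the C9–O bond.

Step 9
Reactants: 16 methyl 2-methyl-3-oxobutanoate
Product: 17 methyl 2-diazopropanoate
Conditions: p-ABSA, DBU, MeCN, 0 °C → rt
Reagents that add atoms: 4-acetamidobenzenesulfonyl azide, CC(=O)Nc1ccc(cc1)S(=O)(=O)N=[N+]=[N-]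
Why: Deacylative Regitz diazo transfer, in which the azide transfers N2 to the alpha-carbon and the acetyl group leaves on the sulfonamide nitrogen.

Step 10
Reactants: 15 2α,4α-bis(triethylsilyloxy)-5β,9β-epoxy-11,12,13-trinor-1αH,10βH-guai-7-ene; 17 methyl 2-diazopropanoate
Product: 19 methyl (11S)-2α,4α-bis(triethylsilyloxy)-5β,11-epoxy-1αH,7αH,10βH-guai-8-en-12-oate, via oxonium ylide 18 (not isolated)
Conditions: Rh2(OAc)4 (2 mol%), CH2Cl2, 25 °C, slow addition of 17 (3 equiv)
Reagents that add atoms: none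
Why: Proposed new method: the carbenoid formed from 17 and Rh2(OAc)4 is trapped by the exposed lone pair of the bridging oxygen of 15 that points over the C6–C7=C8 bridge, and in ylide 18 the carbanion C11 bonds to C7 while the allylic C9–O bond breaks in a concerted, symmetry-allowed [2,3]-sigmatropic shift, so that the six-membered ring O–C5–C6–C7=C8–C9 becomes the five-membered ring C (O–C5–C6–C7–C11) and C8=C9 remains. The closest known reaction types are the metal-carbenoid oxonium-ylide [2,3]-rearrangement of acyclic allyl ethers and the [2,3]-ring contraction of six-membered cyclic allylic ammonium and sulfonium ylides to 3-vinyl five-membered heterocycles; a bridged dihydropyran has not been used. Ring C closes by C7–C11 bond formation through a five-membered envelope transition state (C11, O, C9, C8, C7) held in a norbornane-like array that the boat-shaped oxabicycle already presents. C7 is set by suprafacial delivery of C11 from the face that carries the oxygen bridge (β), and C11 by the orientation of the planar ylide carbon: the CO2Me group should lie over the open C8=C9 flank (C9 bears only H) and the smaller CH3 over C6 beside the crowded C4, which is the 11S arrangement needed for lactonisation onto C8. The step needs ylide formation at oxygen to outrun cyclopropanation of C7=C8 and 1,2-hydride shift of the carbenoid, and the [2,3]-shift to outrun a [1,2]-shift; the tied-back, Lewis-basic bridging oxygen, slow addition of excess 17 and the alignment of the C9–O bond with the C7=C8 pi system should secure this.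

Step 11
Reactants: 19 methyl (11S)-2α,4α-bis(triethylsilyloxy)-5β,11-epoxy-1αH,7αH,10βH-guai-8-en-12-oate
Product: 21 (11S)-2α,4α-bis(triethylsilyloxy)-5β,11-epoxy-9α-iodo-1αH,7αH,8αH,10βH-guaian-12,8-olide, via carboxylic acid 20 (not isolated)
Conditions: LiOH, THF/MeOH/H2O, 50 °C; then NaHCO3, I2, KI, 0 °C → rt
Reagents that add atoms: lithium hydroxide, [Li+].[OH-]; iodine, II
Why: Saponification followed by iodolactonisation, in which the C12 carboxylate held on the β-face opens the α-iodonium ion of C8=C9 at C8 in an anti addition that closes the five-membered lactone, so C8 is set (O β, H α) and iodine sits α on C9.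

Step 12
Reactants: 21 (11S)-2α,4α-bis(triethylsilyloxy)-5β,11-epoxy-9α-iodo-1αH,7αH,8αH,10βH-guaian-12,8-olide
Product: 22 (11S)-2α,4α-bis(triethylsilyloxy)-5β,11-epoxy-1αH,7αH,8αH,10βH-guaian-12,8-olide
Conditions: Bu3SnH, AIBN (cat.), PhH, 80 °C
Reagents that add atoms: none
Why: Radical-chain reduction of the secondary iodide, which removes the C9 stereocentre and leaves lactone, ether and silyl ethers untouched.

Step 13
Reactants: 22 (11S)-2α,4α-bis(triethylsilyloxy)-5β,11-epoxy-1αH,7αH,8αH,10βH-guaian-12,8-olide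
Product: 23 (11S)-2α,4α-dihydroxy-5β,11-epoxy-1αH,7αH,8αH,10βH-guaian-12,8-olide
Conditions: HF·pyridine, THF/pyridine, 0 °C → rt
Reagents that add atoms: none
Why: Fluoride cleaves both triethylsilyl ethers under buffered conditions that neither open the lactone nor ionise the tertiary C4 alcohol.

Step 14
Reactants: 23 (11S)-2α,4α-dihydroxy-5β,11-epoxy-1αH,7αH,8αH,10βH-guaian-12,8-olide; 24 angelic acid
Product: 26 (11S)-2α-angeloyloxy-4α-hydroxy-5β,11-epoxy-1αH,7αH,8αH,10βH-guaian-12,8-olide (CNP0293659.1), via mixed anhydride 25 (not isolated)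
Conditions: 2,4,6-Cl3C6H2COCl, Et3N, PhMe, 25 °C; then 23, 80 °C (no DMAP)
Reagents that add atoms: none
Why: Yamaguchi esterification, in which the mixed anhydride acylates the secondary C2 hydroxyl while the tertiary C4 hydroxyl is too hindered to react, and the DMAP-free protocol should limit Z to E isomerisation of the angelate.

Compound list
1 | 2-acetylfuran | CC(=O)c1ccco1 | starting material
2 | (E)-crotonaldehyde | C/C=C/C=O | starting material
3 | 1-(furan-2-yl)vinyl diisopinocampheylborinate (boron enolate) | C=C(OB([C@H]1C[C@H]2C[C@@H]([C@@H]1C)C2(C)C)[C@H]1C[C@H]2C[C@@H]([C@@H]1C)C2(C)C)c1ccco1 | intermediate (not isolated)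
4 | (S,E)-1-(furan-2-yl)-3-hydroxyhex-4-en-1-one | C/C=C/[C@@H](O)CC(=O)c1ccco1 | intermediate
5 | (2R,4S,E)-2-(furan-2-yl)hept-5-ene-2,4-diol | C/C=C/[C@@H](O)C[C@@](C)(O)c1ccco1 | intermediate
6 | (2R,4S,E)-2-(furan-2-yl)-2,4-bis(triethylsilyloxy)hept-5-ene | C/C=C/[C@@H](O[Si](CC)(CC)CC)C[C@@](C)(O[Si](CC)(CC)CC)c1ccco1 | intermediate
7 | 5-lithio derivative of 6 | C/C=C/[C@@H](O[Si](CC)(CC)CC)C[C@@](C)(O[Si](CC)(CC)CC)c1ccc([Li])o1 | intermediate (not isolated)
8 | {5-[(2R,4S,E)-2,4-bis(triethylsilyloxy)hept-5-en-2-yl]furan-2-yl}methanol | C/C=C/[C@@H](O[Si](CC)(CC)CC)C[C@@](C)(O[Si](CC)(CC)CC)c1ccc(CO)o1 | intermediate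
9 | 6-[(2R,4S,E)-2,4-bis(triethylsilyloxy)hept-5-en-2-yl]-6-hydroxy-2H-pyran-3(6H)-one (C6 epimers) | C/C=C/[C@@H](O[Si](CC)(CC)CC)C[C@@](C)(O[Si](CC)(CC)CC)C1(O)OCC(=O)C=C1 | intermediate
10 | 6-methanesulfonate of 9 | C/C=C/[C@@H](O[Si](CC)(CC)CC)C[C@@](C)(O[Si](CC)(CC)CC)C1(OS(C)(=O)=O)OCC(=O)C=C1 | intermediate (not isolated)
11 | 6-[(2R,4S,E)-2,4-bis(triethylsilyloxy)hept-5-en-2-yl]pyrylium-3-olate | C/C=C/[C@@H](O[Si](CC)(CC)CC)C[C@@](C)(O[Si](CC)(CC)CC)c1ccc([O-])c[o+]1 | intermediate (not isolated)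
12 | 2α,4α-bis(triethylsilyloxy)-5β,9β-epoxy-11,12,13-trinor-1αH,10βH-guai-6-en-8-one | CC[Si](CC)(CC)O[C@H]1C[C@@](C)(O[Si](CC)(CC)CC)[C@@]23C=CC(=O)[C@H](O3)[C@@H](C)[C@H]12 | intermediate
13 | 8-(p-toluenesulfonylhydrazone) of 12 | CC[Si](CC)(CC)O[C@H]1C[C@@](C)(O[Si](CC)(CC)CC)[C@@]23C=CC(=NNS(=O)(=O)c4ccc(C)cc4)[C@H](O3)[C@@H](C)[C@H]12 | intermediate
14 | 8-diazenyl-2α,4α-bis(triethylsilyloxy)-5β,9β-epoxy-11,12,13-trinor-1αH,10βH-guai-6-ene | CC[Si](CC)(CC)O[C@H]1C[C@@](C)(O[Si](CC)(CC)CC)[C@@]23C=CC(N=N)[C@H](O3)[C@@H](C)[C@H]12 | intermediate (not isolated)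
15 | 2α,4α-bis(triethylsilyloxy)-5β,9β-epoxy-11,12,13-trinor-1αH,10βH-guai-7-ene | CC[Si](CC)(CC)O[C@H]1C[C@@](C)(O[Si](CC)(CC)CC)[C@@]23CC=C[C@H](O3)[C@@H](C)[C@H]12 | intermediate
16 | methyl 2-methyl-3-oxobutanoate | COC(=O)C(C)C(C)=O | starting material
17 | methyl 2-diazopropanoate | COC(=O)C(C)=[N+]=[N-] | intermediate
18 | oxonium ylide of 15 carrying the 1-methoxycarbonylethylide on the bridging oxygen | CC[Si](CC)(CC)O[C@H]1C[C@@](C)(O[Si](CC)(CC)CC)[C@@]23CC=C[C@H]([O+]3[C-](C)C(=O)OC)[C@@H](C)[C@H]12 | intermediate (not isolated)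
19 | methyl (11S)-2α,4α-bis(triethylsilyloxy)-5β,11-epoxy-1αH,7αH,10βH-guai-8-en-12-oate | CC[Si](CC)(CC)O[C@H]1C[C@@](C)(O[Si](CC)(CC)CC)[C@@]23C[C@@H](C=C[C@@H](C)[C@H]12)[C@@](C)(C(=O)OC)O3 | intermediate
20 | (11S)-2α,4α-bis(triethylsilyloxy)-5β,11-epoxy-1αH,7αH,10βH-guai-8-en-12-oic acid | CC[Si](CC)(CC)O[C@H]1C[C@@](C)(O[Si](CC)(CC)CC)[C@@]23C[C@@H](C=C[C@@H](C)[C@H]12)[C@@](C)(C(=O)O)O3 | intermediate (not isolated)
21 | (11S)-2α,4α-bis(triethylsilyloxy)-5β,11-epoxy-9α-iodo-1αH,7αH,8αH,10βH-guaian-12,8-olide | CC[Si](CC)(CC)O[C@H]1C[C@@](C)(O[Si](CC)(CC)CC)[C@@]23C[C@H]4[C@@H]([C@@H](I)[C@@H](C)[C@H]12)OC(=O)[C@@]4(C)O3 | intermediate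
22 | (11S)-2α,4α-bis(triethylsilyloxy)-5β,11-epoxy-1αH,7αH,8αH,10βH-guaian-12,8-olide | CC[Si](CC)(CC)O[C@H]1C[C@@](C)(O[Si](CC)(CC)CC)[C@@]23C[C@H]4[C@@H](C[C@@H](C)[C@H]12)OC(=O)[C@@]4(C)O3 | intermediate
23 | (11S)-2α,4α-dihydroxy-5β,11-epoxy-1αH,7αH,8αH,10βH-guaian-12,8-olide | O[C@H]1C[C@@](C)(O)[C@@]23C[C@H]4[C@@H](C[C@@H](C)[C@H]12)OC(=O)[C@@]4(C)O3 | intermediate
24 | angelic acid, (Z)-2-methylbut-2-enoic acid | C/C=C(/C)C(=O)O | starting material
25 | angelic 2,4,6-trichlorobenzoic anhydride | C/C=C(/C)C(=O)OC(=O)c1c(Cl)cc(Cl)cc1Cl | intermediate (not isolated)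
26 | (11S)-2α-angeloyloxy-4α-hydroxy-5β,11-epoxy-1αH,7αH,8αH,10βH-guaian-12,8-olide (CNP0293659.1) | C/C=C(/C)C(=O)O[C@H]1C[C@@](C)(O)[C@@]23C[C@H]4[C@@H](C[C@@H](C)[C@H]12)OC(=O)[C@@]4(C)O3 | target

Total step count: 14
Longest linear sequence: 13 steps (steps 1–8 and 10–14, from 2-acetylfuran); step 9 is a one-step side branch.

Steps most likely to fail

Step 10 (Proposed new method). The carbenoid may be consumed by cyclopropanation of C7=C8, by 1,2-hydride shift to methyl acrylate or by dimerisation before it reaches the hindered bridging oxygen. The ylide may also take a [1,2]-shift, or rearrange with the ester on the C6 side of C11, from which ring D cannot close. The fallback uses known chemistry, sets out from 12 and comes back at 22; it closes ring C by O–H insertion and gives up the ring contraction. Conjugate reduction of the enone with LiBH(s-Bu)3 (THF, −78 °C) and alkylation of the C7 enolate with methyl bromoacetate on the face of the oxygen bridge should give methyl 2α,4α-bis(triethylsilyloxy)-5β,9β-epoxy-8-oxo-13-nor-1αH,7αH,10βH-guaian-12-oate F1. SmI2 (THF/MeOH, −78 °C) cleaves the C9–O bond alpha to the ketone and should give methyl 2α,4α-bis(triethylsilyloxy)-5β-hydroxy-8-oxo-13-nor-1αH,7αH,10βH-guaian-12-oate F2. NaBH4 (MeOH, 0 °C) should reduce C8 from the α-face, and the 8β-alkoxide lactonises to 2α,4α-bis(triethylsilyloxy)-5β-hydroxy-13-nor-1αH,7αH,8αH,10βH-guaian-12,8-olide F3. Detrifluoroacetylative diazo transfer (LiN(SiMe3)2, CF3CO2CH2CF3; then MsN3, Et3N) gives 11-diazo-2α,4α-bis(triethylsilyloxy)-5β-hydroxy-13-nor-1αH,7αH,8αH,10βH-guaian-12,8-olide F4. Rh2(OAc)4 (CH2Cl2, rt) inserts the carbenoid into the O–H bond of the C5 hydroxyl and closes the five-membered ether of 2α,4α-bis(triethylsilyloxy)-5β,11-epoxy-13-nor-1αH,7αH,8αH,10βH-guaian-12,8-olide F5. LiN(i-Pr)2 then MeI (THF, −78 °C) methylates C11 on its only open face and gives 22.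

Step 6. Ionisation of the hindered tertiary ketal may be slow, and the betaine may dimerise or decompose before it is captured by the unactivated (E)-alkene; facial control by the tether may also be incomplete. The fallback sets out from 6, comes back at 15 and replaces the oxidopyrylium by a more reactive rhodium carbonyl ylide. NaClO2/NaH2PO4 (t-BuOH/H2O) should oxidise the furan of 6 to (2Z,5R,7S,8E)-5-methyl-4-oxo-5,7-bis(triethylsilyloxy)deca-2,8-dienoic acid F6. Zn/AcOH reduces the ene-dione alkene to (5R,7S,E)-5-methyl-4-oxo-5,7-bis(triethylsilyloxy)dec-8-enoic acid F7. i-BuOCOCl/Et3N then Me3SiCHN2 gives (6R,8S,E)-1-diazo-6-methyl-6,8-bis(triethylsilyloxy)undec-9-ene-2,5-dione F8. Rh2(OAc)4 (CH2Cl2) forms the six-membered carbonyl ylide from the C5 ketone and the C9 carbenoid, which adds across the tethered alkene in an intramolecular [3+2] cycloaddition to 2α,4α-bis(triethylsilyloxy)-5β,9β-epoxy-11,12,13-trinor-1αH,10βH-guaian-8-one F9. KN(SiMe3)2/PhNTf2 gives 2α,4α-bis(triethylsilyloxy)-5β,9β-epoxy-11,12,13-trinor-1αH,10βH-guai-7-en-8-yl trifluoromethanesulfonate F10; only C7 can enolise because C9 is a bridgehead. Pd(OAc)2/PPh3 with Bu3N/HCO2H (DMF, 60 °C) reduces the triflate to 15.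

Step 2. The 1,3-induction from the magnesium chelate may be weak for a furyl ketone, and retro-aldol cleavage of the alkoxide may compete. The fallback sets out from 4, comes back at 6 and replaces substrate control by catalyst control. Et3SiCl/imidazole (DMF) gives (S,E)-1-(furan-2-yl)-3-(triethylsilyloxy)hex-4-en-1-one F11. Catalytic asymmetric addition of Me2Zn (Ti(OiPr)4, chiral bis(sulfonamide) diol ligand of the antipode that delivers methyl to the face giving 4R) should give (2R,4S,E)-2-(furan-2-yl)-4-(triethylsilyloxy)hept-5-en-2-ol F12. Et3SiOTf/2,6-lutidine then silylates the tertiary hydroxyl and gives 6.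

Further compounds
F1 | step 10 | methyl 2α,4α-bis(triethylsilyloxy)-5β,9β-epoxy-8-oxo-13-nor-1αH,7αH,10βH-guaian-12-oate | CC[Si](CC)(CC)O[C@H]1C[C@@](C)(O[Si](CC)(CC)CC)[C@@]23C[C@H](CC(=O)OC)C(=O)[C@H](O3)[C@@H](C)[C@H]12
F2 | step 10 | methyl 2α,4α-bis(triethylsilyloxy)-5β-hydroxy-8-oxo-13-nor-1αH,7αH,10βH-guaian-12-oate | CC[Si](CC)(CC)O[C@H]1C[C@@](C)(O[Si](CC)(CC)CC)[C@@]2(O)C[C@H](CC(=O)OC)C(=O)C[C@@H](C)[C@H]12
F3 | step 10 | 2α,4α-bis(triethylsilyloxy)-5β-hydroxy-13-nor-1αH,7αH,8αH,10βH-guaian-12,8-olide | CC[Si](CC)(CC)O[C@H]1C[C@@](C)(O[Si](CC)(CC)CC)[C@@]2(O)C[C@H]3[C@@H](C[C@@H](C)[C@H]12)OC(=O)C3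
F4 | step 10 | 11-diazo-2α,4α-bis(triethylsilyloxy)-5β-hydroxy-13-nor-1αH,7αH,8αH,10βH-guaian-12,8-olide | CC[Si](CC)(CC)O[C@H]1C[C@@](C)(O[Si](CC)(CC)CC)[C@@]2(O)C[C@H]3[C@@H](C[C@@H](C)[C@H]12)OC(=O)C3=[N+]=[N-]
F5 | step 10 | 2α,4α-bis(triethylsilyloxy)-5β,11-epoxy-13-nor-1αH,7αH,8αH,10βH-guaian-12,8-olide | CC[Si](CC)(CC)O[C@H]1C[C@@](C)(O[Si](CC)(CC)CC)[C@@]23C[C@H]4[C@@H](C[C@@H](C)[C@H]12)OC(=O)[C@H]4O3
F6 | step 6 | (2Z,5R,7S,8E)-5-methyl-4-oxo-5,7-bis(triethylsilyloxy)deca-2,8-dienoic acid | C/C=C/[C@@H](O[Si](CC)(CC)CC)C[C@@](C)(O[Si](CC)(CC)CC)C(=O)/C=C\C(=O)O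
F7 | step 6 | (5R,7S,E)-5-methyl-4-oxo-5,7-bis(triethylsilyloxy)dec-8-enoic acid | C/C=C/[C@@H](O[Si](CC)(CC)CC)C[C@@](C)(O[Si](CC)(CC)CC)C(=O)CCC(=O)O
F8 | step 6 | (6R,8S,E)-1-diazo-6-methyl-6,8-bis(triethylsilyloxy)undec-9-ene-2,5-dione | C/C=C/[C@@H](O[Si](CC)(CC)CC)C[C@@](C)(O[Si](CC)(CC)CC)C(=O)CCC(=O)C=[N+]=[N-]
F9 | step 6 | 2α,4α-bis(triethylsilyloxy)-5β,9β-epoxy-11,12,13-trinor-1αH,10βH-guaian-8-one | CC[Si](CC)(CC)O[C@H]1C[C@@](C)(O[Si](CC)(CC)CC)[C@@]23CCC(=O)[C@H](O3)[C@@H](C)[C@H]12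
F10 | step 6 | 2α,4α-bis(triethylsilyloxy)-5β,9β-epoxy-11,12,13-trinor-1αH,10βH-guai-7-en-8-yl trifluoromethanesulfonate | CC[Si](CC)(CC)O[C@H]1C[C@@](C)(O[Si](CC)(CC)CC)[C@@]23CC=C(OS(=O)(=O)C(F)(F)F)[C@H](O3)[C@@H](C)[C@H]12
F11 | step 2 | (S,E)-1-(furan-2-yl)-3-(triethylsilyloxy)hex-4-en-1-one | C/C=C/[C@@H](O[Si](CC)(CC)CC)CC(=O)c1ccco1
F12 | step 2 | (2R,4S,E)-2-(furan-2-yl)-4-(triethylsilyloxy)hept-5-en-2-ol | C/C=C/[C@@H](O[Si](CC)(CC)CC)C[C@@](C)(O)c1ccco1
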